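(All runs come from a simulation with made-up constants, and the scatter is random.)

If the rate of a flask is proportional to its catalyst, doubling the catalyst doubles the rate. That is the bench rule you would bring to these flasks, in which J and G form E with L as catalyst.

| flask | J | G | L | time |
|---|---|---|---|---|
| midnight | 150 mM | 120 mM | 15.0 mM |  |
| spring | 150 mM | 120 mM | 30.0 mM |  |
| summer | 150 mM | 60.0 mM | 15.0 mM |  |
| dusk | 450 mM | 120 mM | 15.0 mM |  |
| dawn | 50.0 mM | 120 mM | 7.50 mM | 64 min |

| midnight run: time / min | midnight run: [E] / mM | spring run: time / min | spring run: [E] / mM | summer run: time / min | summer run: [E] / mM | dusk run: time / min | dusk run: [E] / mM |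
|---|---|---|---|---|---|---|---|
| 4.9 | 24.0 | 4.9 | 32.8 | 4.9 | 13.8 | 4.9 | 41.6 |
| 15 | 55.1 | 15 | 73.2 | 15 | 32.0 | 15 | 87.4 |
| 28 | 80.4 | 28 | 94.7 | 28 | 43.9 | 28 | 108.7 |
| 45 | 96.6 | 45 | 107.6 | 45 | 52.1 | 45 | 116.8 |
| 64 | 107.1 | 64 | 114.5 | 64 | 56.3 | 64 | 120.7 |

(standard deviation of a reading: 1 mM)

- Overall: J + G -> E, with L as catalyst.
- Constant volume, constant temperature.
- A reading of a species includes what of it is bound.
- "The second partner" is G.
- An order is taken over about fifteen percent of the charge, up and down.

- apparent order in [L] of the starting rate, round the charge of the midnight run (the rate where two percent of its J have turned into E)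
- apparent order in [J] of the starting rate, round the charge of the midnight run (the rate where two percent of its J have turned into E) (one fixed amount of E, the same in the runs compared)
- E in the dawn run at 64 min, as a share of the J charged
- which of these the readings show (nothing beyond the main steps / the product decays / the catalyst dies in pairs / an uncatalysed path runs beside)

Try the rule on the spring run, which has twice the L of the midnight run and the same J and G. Once the two flasks have made the same amount of E they hold the same J and G, so the ratio of the times taken to reach that amount reads the ratio of their rates. The midnight run reads 55.1 mM at 15 min, and a straight line between the first two spring readings puts that amount at 10.5 min. So the spring run goes about 1.43 times as fast as the midnight run, not 2.00 times.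

Suppose, then, that the rate has one part proportional to L and another part that ignores L. Doubling L doubles the first part, so the ratio of rates is 1 + φ, and:

φ = ratio − 1 = 0.432

This φ, the share of the midnight rate that passes through L, is the quantity to carry. For a small change in L, the apparent order in L is φ itself. The rule's border is the crossing L_x, the amount of L at which the two parts are equal, with J and G held at the midnight charge:

L_x = L(midnight) × (1 − φ)/φ = 19.7 mM

The midnight run, with 15.0 mM of L, stands at 0.761 of this reading of the crossing, so I read the two parts as of like size, with a path running beside the catalyst.

The dusk run tests this. It has 3.00 times the J of the midnight run, and the same straight-line reading puts the midnight amount at 7.88 min, so it goes roughly 1.90 times as fast, an order in J of about 0.586. If the uncatalysed part grows in step with J and the catalysed part stays as it is, the ratio should be: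

3.00 × (1 − φ) + φ = 2.14

The dusk reading is a little less than this, so the catalysed part shows no rise with J, and I take it as roughly indifferent to J.

The dawn run has half the L and a third the J of the midnight run. For the midnight starting rate I run E/t of its first two readings back in a straight line to zero time, which gives about 5.49 mM min⁻¹. Scaling each part gives:

dawn starting rate = 2.23 mM min⁻¹

catalysed share at dawn = 0.533

J is the limiting reagent in the dawn run, 50.0 mM against 120 mM of G. Roughly, I let the rate fall in step with J and scale it by the mean G, 95.0 mM, over the charge of G:

E/J charged = 1 − exp(−rate/J × mean G/G charged × time) = 89.5%

The forecast gives orders of 0.55 in L and 0.55 in J, 91% for the dawn run, and "nothing beyond the main steps", reading the half orders as “a dimeric or bound resting state of the catalyst”, whereas I read a path beside L.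

The flask gives an order of 0.54 in L and 0.56 in J, 90.5% for the dawn run, and this verdict: an uncatalysed path runs beside.

    L + J ⇌ LJ, settled at all times (16.80 M⁻¹)
    LJ + G ⇌ LJG, settled at all times (4.750 M⁻¹)
    LJG → E + L (0.7920 min⁻¹)
    J + G → E (0.1320 M⁻¹ min⁻¹)

The order near one half in L round the midnight charge is due to the uncatalysed step J + G → E. With that step taken away, the order in L there is 0.96 rather than 0.54, against the φ of 0.432 read from the spring and midnight runs. Carried to the dawn run, φ gave the uncatalysed path about 46.7% of the starting rate, and without that path the dawn run reaches 80.9% of its J at 64 min instead of 90.5%.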